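Readings and results were generated by integration for an exercise, and the scatter is random.

Every flask was to be read at 3.0 h, so I wanted the amount of target standing at that moment.

| flask | solid substrate | temperature | remark | time |
|---|---|---|---|---|
| elm | 1.3 M | 10 °C | run made earlier |  |
| ash | 2 M | 40 °C | run made earlier |  |
| autumn | 0.92 M |  | at 65 °C until 50 min, from then on at 15 °C | 3.0 h |
| summer | 0.92 M | 40 °C |  | 3.0 h |
| noon | 0.92 M | 65 °C |  | 3.0 h |
| midnight | 0.92 M | 15 °C |  | 3.0 h |

- elm (time / h: target / %, solid substrate / %): 2.00: 0.3, 90.9; 4.00: 1.0, 89.1; 6.00: 2.4, 86.7; 8.00: 3.2, 85.2; 12.0: 5.4, 81.0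
- ash (time / h: target / %, solid substrate / %): 0.167: 0.5, 98.0; 0.500: 1.3, 94.8; 0.833: 2.1, 91.4; 1.33: 3.8, 87.0; 2.00: 6.2, 80.0; 2.50: 7.2, 75.3

(readings scatter by 0.3 percentage points)

- given per volume of solution although it is solid: solid substrate
- at the start none of the solid substrate is in solution
- what has only dissolved of solid substrate counts as not reacted

- the flask with the highest amount of target, in percent of the solid substrate charged ("all alike" if they lie within 1.5 percentage points) (autumn / summer / noon / midnight / all alike)
- final target, as a percentage of the solid substrate charged, in autumn
- final target, as a percentage of the solid substrate charged, in summer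
- final target, as a percentage of the solid substrate charged, in noon
- final target, as a percentage of the solid substrate charged, in midnight

1. In ash, at 40 °C, solid substrate read 94.8% at 0.500 h and 75.3% at 2.50 h. The early loss was 0.208 M h⁻¹ and the loss over the whole run 0.198 M h⁻¹, a zero-order line. I called this whole-run value the dissolution flux: the fall of c(solid substrate) per hour while solid stands.

2. I assumed that what dissolves reacts on at the pace it dissolves, a steady state, and that the flux does not depend on the size of the charge while solid stands. So I carried the flux unchanged from ash to summer, which has the same temperature and a smaller charge. Over 3.0 h that gave a loss of 0.593 M, or 64.4% of the summer charge.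

3. Ash had turned 0.291 of its lost solid substrate into target, as read at 2.50 h. Taking that reading as the share in summer at 3.0 h, I reckoned 18.8% target.

4. The weak link was the smaller charge, since the straight line ends when the solid does. At this flux I reckoned the summer charge good for 4.66 h, longer than the reading time, so I kept the straight line up to that time. I had no reading above 40 °C, so I left noon and autumn unreckoned; midnight I did not reckon either, and I committed to the summer figure.

The forecast gave autumn 18%, summer 17%, “less if the solid runs out”, noon 20% and midnight 2.5%, and named noon highest.

Summer gave 18.1%, the highest, against 8.81% in autumn, 9.32% in noon and 2.38% in midnight. At 3.00 h, starting material in summer stood at 2.91%, made 1.00 times as fast as it was used. The flux had put the loss of solid substrate in summer at 64.4%, which leaves 35.6%, and the summer flask held 36.4% of it at 3.00 h.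

    intermediate ⇌ isomer of the product (K = 2.80, k = 1.20 × 10⁻⁴ s⁻¹, Ea = 93.0 kJ mol⁻¹, ΔH = −37.0 kJ mol⁻¹)
    starting material → intermediate (k = 0.00200 s⁻¹, Ea = 97.0 kJ mol⁻¹)
    intermediate ⇌ target (K = 0.690, k = 0.00280 s⁻¹, Ea = 99.0 kJ mol⁻¹, ΔH = −37.0 kJ mol⁻¹)
    solid substrate ⇌ starting material, rate k4*(cs4 - [starting material]) while solid is left; crystals form when [starting material] > cs4 (solubility = 0.0990 M, k = 7.40 × 10⁻⁴ s⁻¹)
    (constants at 40 °C)

Read at 12 h, the same summer flask outlasts the 4.66 h the flux allows its charge, so I expected no solid substrate there. The computed flask had 0% of it left, with 16.0% target.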